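**Plan**

- Cuts: C11=C12 (olefination, then diimide) divides the target into an ent-drimenyl sulfone and a finished 1,2-dioxane aldehyde. In the decalin, C1–C2 and C3–C4 are cut together so that ring A falls away from a carvone-derived ring B. The dioxane is cut at O–C16 and O–C13.
- Enabling feature: ring A links the gem-dimethyl carbon C4 (on ring-fusion C5) to the CH2 C1 on the quaternary, hence non-enolisable, ring-fusion C10 through the two-carbon bridge C2–C3. An isopropenyl on C5 and a formyl on C10 of a cyclohexenone are therefore a tertiary-radical donor and an aldol acceptor that one enal can span.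
- Forward order: (S)-carvone supplies ring B; C10 is made quaternary; ring A is annulated in one operation and its helper groups removed; C11 follows by methylenation and hydroboration. The dioxane is built separately from geraniol and a propionate aldol, and the fragments are joined last.
- Stereochemistry: C5 is bought. C10 is set by alkylation anti to the isopropenyl, which also fixes the trans ring fusion. C9 comes from hydroboration anti to the angular methyl. C13 comes from Sharpless epoxidation followed by invertive perhydrolysis. C17 and C16 come from an Evans syn aldol, with C16 inverted when the peroxide ring closes.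

Key step: step 4

Remark: atom labels follow drimane numbering for the decalin (C1–C10, C11 = CH2 on C9) and continue along the side chain to the ester carbon C18; C13 and C16 carry the peroxide oxygens.

**Route**

Step 1
Reactants: 1 (S)-(+)-carvone
Product: 2 (5S,6R)-2,6-dimethyl-5-(prop-1-en-2-yl)cyclohex-2-en-1-one (trans-6-methylcarvone; the cis C6 epimer is carried along)
Conditions: LiN(iPr)2 (LDA), THF, −78 °C; MeI, −78 → 0 °C
Reagents that add atoms: iodomethane CI
Why: kinetic deprotonation gives the cross-conjugated α'-enolate, which is methylated at C6 (enolate alkylation); this centre is planarised again in step 2, so its configuration is immaterial.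

Step 2
Reactants: 2 trans-6-methylcarvone
Product: 3 (5R,6S)-6-(hydroxymethyl)-2,6-dimethyl-5-(prop-1-en-2-yl)cyclohex-2-en-1-one
Conditions: LiN(iPr)2 (LDA), THF, −78 °C; monomeric CH2O (cracked paraformaldehyde), −78 °C; aqueous work-up
Reagents that add atoms: formaldehyde C=O
Why: aldol hydroxymethylation of the tetrasubstituted α'-enolate; the electrophile should enter anti to the adjacent isopropenyl group (pseudo-axial to relieve A(1,2) strain), so the quaternary carbon (future C10) forms with CH2OH trans to isopropenyl.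

Step 3
Reactants: 3 hydroxymethyl ketone
Product: 4 (1S,6R)-1,3-dimethyl-2-oxo-6-(prop-1-en-2-yl)cyclohex-3-ene-1-carbaldehyde
Conditions: Dess–Martin periodinane, NaHCO3, CH2Cl2, 0 °C → rt
Reagents that add atoms: none
Why: Dess–Martin oxidation of the neopentyl primary alcohol gives the non-enolisable α-formyl ketone under neutral conditions that avoid retro-Claisen deformylation.

Step 4
Reactants: 4 keto aldehyde; 5 acrolein
Product: 6 (4aR,8aS)-1-hydroxy-4,4,7,8a-tetramethyl-8-oxo-1,2,3,4,4a,5,8,8a-octahydronaphthalene-2-carbaldehyde (trans-fused; diastereomers at C1 and C2)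
Conditions: Fe(acac)3 (0.3 equiv), PhSiH3 (2.5 equiv), acrolein (3 equiv), EtOH/(CH2OH)2, 0 °C → rt
Reagents that add atoms: none
Why: Hydrogen-atom transfer from the iron hydride (Fe(acac)3/PhSiH3) to the CH2 terminus of the isopropenyl group gives the tertiary C4 radical (this hydrogen completes the gem-dimethyl group), which adds to the β-carbon of acrolein (Giese addition, C3–C4 bond); divalent iron then reduces the α-formyl radical to an iron enolate, which attacks the neighbouring non-enolisable aldehyde on C10 (aldol, C1–C2 bond). The closest known reaction type is the hydrogen-atom-transfer-initiated radical conjugate addition/aldol (radical–polar crossover) annulation of alkenyl aldehydes with enones and enals, an extension of iron-hydride reductive olefin coupling. Ring A is closed by an intermolecular radical addition followed by a 6-(enolexo)-exo-trig aldol closure. No permanent stereocentre is created: C4 becomes achiral, C1 and C2 are erased in steps 5 and 6, and the trans ring fusion is dictated by the trans relation of CHO (on C10) and isopropenyl (on C5) set in step 2. The step needs hydrogen-atom transfer to the electron-rich 1,1-disubstituted alkene and not to the electron-poor enone or acrolein (polarity matching), radical capture by acrolein faster than a 1,5-hydrogen shift from the formyl group (high acrolein concentration), and aldol closure on the aldehyde and not on the C9 ketone (fused six-membered ring against a bridged one).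

Step 5
Reactants: 6 keto aldol
Product: 8 (4aR,8aR)-4,4,7,8a-tetramethyl-8-oxo-3,4,4a,5,8,8a-hexahydronaphthalene-2-carbaldehyde, via mesylate 7 (not isolated)
Conditions: MsCl, Et3N, CH2Cl2, 0 °C → rt
Reagents that add atoms: none
Why: sulfene-mediated mesylation of the hindered C1 alcohol and E1cB elimination through the C2 enolate of the aldehyde (aldol dehydration) should give the conjugated enal whatever the C1/C2 configuration.

Step 6
Reactants: 8 enal
Product: 9 (4aR,8aR)-2,5,5,8a-tetramethyl-4a,5,6,8a-tetrahydronaphthalen-1(4H)-one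
Conditions: [Rh(cod)Cl]2 (5 mol%), dppp (10 mol%), diglyme, 160 °C
Reagents that add atoms: none
Why: Tsuji–Wilkinson decarbonylation (formyl C–H oxidative addition, CO extrusion, C–H reductive elimination) excises the helper carbon; migration of the ring A double bond to C2=C3 would be harmless, since both isomers give 10 in step 7.

Step 7
Reactants: 9 dienone
Product: 10 (4aR,8aR)-2,5,5,8a-tetramethyl-4a,5,6,7,8,8a-hexahydronaphthalen-1(4H)-one
Conditions: H2 (1 atm), RhCl(PPh3)3 (5 mol%), PhH/EtOH, rt
Reagents that add atoms: none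
Why: homogeneous hydrogenation with RhCl(PPh3)3 should reduce the cis-disubstituted ring A alkene far faster than the trisubstituted, conjugated C7=C8 bond.

Step 8
Reactants: 10 enone
Product: 11 ent-drima-7,9(11)-diene
Conditions: Ph3PCH3Br, KOtBu, toluene, 90 °C
Reagents that add atoms: methylenetriphenylphosphorane C=P(c1ccccc1)(c1ccccc1)c1ccccc1
Why: Wittig methylenation of the hindered ketone, which has no α-hydrogen (C10 quaternary, C8 sp2), gives the exocyclic conjugated diene.

Step 9
Reactants: 11 ent-drima-7,9(11)-diene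
Product: 13 ent-drimenol, via alkylborane 12 (not isolated)
Conditions: 9-BBN, THF, 65 °C; then NaOH, 30% H2O2, 0 °C → rt
Reagents that add atoms: hydrogen peroxide OO
Why: anti-Markovnikov hydroboration–oxidation of the exocyclic C9=C11 bond (9-BBN ignores the trisubstituted ring alkene); hydrogen should reach C9 on the face opposite the axial C10 methyl, placing CH2OH cis to that methyl and so setting C9.

Step 10
Reactants: 13 ent-drimenol
Product: 14 5-({[(1R,4aR,8aR)-2,5,5,8a-tetramethyl-1,4,4a,5,6,7,8,8a-octahydronaphthalen-1-yl]methyl}sulfanyl)-1-phenyl-1H-tetrazole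
Conditions: 1-phenyl-1H-tetrazole-5-thiol, PPh3, DIAD, THF, 0 °C → rt
Reagents that add atoms: 1-phenyl-1H-tetrazole-5-thiol Sc1nnnn1-c1ccccc1
Why: Mitsunobu thioetherification of the primary alcohol; no stereocentre is touched.

Step 11
Reactants: 14 sulfide
Product: 15 5-({[(1R,4aR,8aR)-2,5,5,8a-tetramethyl-1,4,4a,5,6,7,8,8a-octahydronaphthalen-1-yl]methyl}sulfonyl)-1-phenyl-1H-tetrazole
Conditions: (NH4)6Mo7O24·4H2O (10 mol%), 30% H2O2, EtOH, 0 °C → rt
Reagents that add atoms: hydrogen peroxide OO
Why: molybdate-catalysed sulfide-to-sulfone oxidation, which should leave the unactivated trisubstituted alkene alone.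

Step 12
Reactants: 16 geraniol
Product: 17 geranyl tert-butyldimethylsilyl ether
Conditions: TBSCl, imidazole, DMF, rt
Reagents that add atoms: tert-butyldimethylsilyl chloride CC(C)(C)[Si](C)(C)Cl
Why: silylation protects the allylic hydroxyl through the aldol sequence.

Step 13
Reactants: 17 geranyl silyl ether
Product: 18 tert-butyl{[(2E)-5-(3,3-dimethyloxiran-2-yl)-3-methylpent-2-en-1-yl]oxy}dimethylsilane (racemic at the oxirane carbon)
Conditions: mCPBA (1.0 equiv), CH2Cl2, −20 °C
Reagents that add atoms: 3-chloroperoxybenzoic acid OOC(=O)c1cccc(Cl)c1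
Why: Prilezhaev epoxidation should select the remote, more electron-rich 6,7-alkene over the 2,3-alkene deactivated by the allylic oxygen; the epoxide is destroyed in step 14.

Step 14
Reactants: 18 epoxide
Product: 20 (4E)-6-[(tert-butyldimethylsilyl)oxy]-4-methylhex-4-enal, via diol 19 (not isolated)
Conditions: H5IO6, THF/H2O, 0 °C
Reagents that add atoms: none
Why: periodic acid hydrolyses the epoxide and cleaves the resulting glycol (Malaprade cleavage), releasing acetone and the aldehyde.

Step 15
Reactants: 20 aldehyde; 21 (S)-4-benzyl-3-propanoyl-1,3-oxazolidin-2-one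
Product: 22 (4S)-4-benzyl-3-[(2S,3R,6E)-8-[(tert-butyldimethylsilyl)oxy]-3-hydroxy-2,6-dimethyloct-6-enoyl]-1,3-oxazolidin-2-one
Conditions: Bu2BOTf, Et3N, CH2Cl2, −78 → 0 °C; then pH 7 buffer, MeOH, 30% H2O2
Reagents that add atoms: none
Why: Evans syn aldol: the Z-boron enolate reacts through a Zimmerman–Traxler chair with one face shielded by the auxiliary, giving the (2S,3R) syn adduct; this sets C17 for good and C16 opposite to the target, as step 21 requires.

Step 16
Reactants: 22 aldol adduct
Product: 23 methyl (2S,3R,6E)-8-[(tert-butyldimethylsilyl)oxy]-3-hydroxy-2,6-dimethyloct-6-enoate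
Conditions: NaOMe (0.3 equiv), MeOH, 0 °C
Reagents that add atoms: methanol (as NaOMe/MeOH) CO
Why: methanolysis of the activated exocyclic imide carbonyl (transesterification) releases the auxiliary; at 0 °C C17 should not epimerise.

Step 17
Reactants: 23 hydroxy ester
Product: 24 methyl (2S,3R,6E)-8-[(tert-butyldimethylsilyl)oxy]-2,6-dimethyl-3-[(methylsulfonyl)oxy]oct-6-enoate
Conditions: MsCl, Et3N, CH2Cl2, −20 °C
Reagents that add atoms: methanesulfonyl chloride CS(=O)(=O)Cl
Why: O-sulfonylation with retention at C16 provides the leaving group for peroxide ring closure; low temperature avoids β-elimination.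

Step 18
Reactants: 24 silyl ether mesylate
Product: 25 methyl (2S,3R,6E)-8-hydroxy-2,6-dimethyl-3-[(methylsulfonyl)oxy]oct-6-enoate
Conditions: HF·pyridine, THF/pyridine, 0 °C → rt
Reagents that add atoms: none
Why: fluoride-mediated desilylation under non-basic conditions spares the β-mesyloxy ester.

Step 19
Reactants: 25 allylic alcohol
Product: 26 methyl (2S,3R)-5-[(2S,3S)-3-(hydroxymethyl)-2-methyloxiran-2-yl]-2-methyl-3-[(methylsulfonyl)oxy]pentanoate
Conditions: Ti(OiPr)4 (10 mol%), L-(+)-diethyl tartrate (12 mol%), t-BuOOH, 4 Å MS, CH2Cl2, −20 °C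
Reagents that add atoms: tert-butyl hydroperoxide CC(C)(C)OO
Why: Sharpless asymmetric epoxidation: with L-(+)-tartrate the (E)-3-methyl allylic alcohol should give the (2S,3S)-epoxy alcohol, as geraniol does, under reagent control that overrides the remote centres; this fixes the C13–O configuration that step 20 inverts.

Step 20
Reactants: 26 epoxy alcohol
Product: 27 methyl (2S,3R,6R,7S)-6-hydroperoxy-7,8-dihydroxy-2,6-dimethyl-3-[(methylsulfonyl)oxy]octanoate
Conditions: anhydrous H2O2 in Et2O, H3PMo12O40 (cat.), rt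
Reagents that add atoms: hydrogen peroxide OO
Why: acid-catalysed perhydrolysis of the trisubstituted epoxide: H2O2 should attack the more substituted carbon (C13) with inversion (borderline SN2 ring opening), setting the quaternary peroxy carbon.

Step 21
Reactants: 27 hydroperoxy mesylate
Product: 28 methyl (2S)-2-{(3S,6R)-6-[(1S)-1,2-dihydroxyethyl]-6-methyl-1,2-dioxan-3-yl}propanoate
Conditions: KOtBu (1.0 equiv), 18-crown-6, THF, −20 → 0 °C
Reagents that add atoms: none
Why: one equivalent of base deprotonates only the hydroperoxide (far more acidic than the alcohols or the ester α-CH), and the α-effect peroxy anion displaces the secondary mesylate by 6-exo-tet SN2 with inversion (intramolecular hydroperoxide alkylation), setting C16 and closing the 1,2-dioxane.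

Step 22
Reactants: 28 dioxane diol
Product: 29 methyl (2S)-2-[(3S,6R)-6-formyl-6-methyl-1,2-dioxan-3-yl]propanoate
Conditions: NaIO4, THF/H2O, 0 °C
Reagents that add atoms: none
Why: Malaprade glycol cleavage removes the sacrificial carbon C11 and unveils the non-enolisable C12 aldehyde; dialkyl peroxides are inert to periodate.

Step 23
Reactants: 15 ent-drimenyl tetrazolyl sulfone; 29 dioxane aldehyde
Product: 30 methyl (2S)-2-[(3S,6R)-6-methyl-6-{2-[(1R,4aR,8aR)-2,5,5,8a-tetramethyl-1,4,4a,5,6,7,8,8a-octahydronaphthalen-1-yl]ethenyl}-1,2-dioxan-3-yl]propanoate (E/Z mixture)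
Conditions: KN(SiMe3)2, THF, −78 °C (15 first, then 29); → rt
Reagents that add atoms: none
Why: Julia–Kocienski olefination (addition, Smiles rearrangement, loss of SO2 and tetrazolate) joins the fragments at C11=C12; alkene geometry is irrelevant, and at −78 °C addition to the aldehyde should outrun attack on the peroxide or the ester.

Step 24
Reactants: 30 skipped diene
Product: 31 methyl (2S)-2-[(3S,6S)-6-methyl-6-{2-[(1R,4aR,8aR)-2,5,5,8a-tetramethyl-1,4,4a,5,6,7,8,8a-octahydronaphthalen-1-yl]ethyl}-1,2-dioxan-3-yl]propanoate (CNP0124238.1)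
Conditions: KO2CN=NCO2K, AcOH, MeOH/CH2Cl2, 0 °C → rt
Reagents that add atoms: none
Why: diimide reduction (concerted syn transfer of H2) should saturate the 1,2-disubstituted C11=C12 bond much faster than the trisubstituted C7=C8 bond and does not touch the O–O bond.

**Compound list**

1 | (S)-(+)-carvone | O=C1C(C)=CC[C@H](C(C)=C)C1 | starting material
2 | (5S,6R)-2,6-dimethyl-5-(prop-1-en-2-yl)cyclohex-2-en-1-one (trans-6-methylcarvone) | O=C1C(C)=CC[C@H](C(C)=C)[C@H]1C | intermediate
3 | (5R,6S)-6-(hydroxymethyl)-2,6-dimethyl-5-(prop-1-en-2-yl)cyclohex-2-en-1-one (CH2OH trans to isopropenyl) | O=C1C(C)=CC[C@H](C(C)=C)[C@@]1(C)CO | intermediate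
4 | (1S,6R)-1,3-dimethyl-2-oxo-6-(prop-1-en-2-yl)cyclohex-3-ene-1-carbaldehyde (CHO trans to isopropenyl) | O=C1C(C)=CC[C@H](C(C)=C)[C@@]1(C)C=O | intermediate
5 | acrolein (prop-2-enal) | C=CC=O | starting material
6 | (4aR,8aS)-1-hydroxy-4,4,7,8a-tetramethyl-8-oxo-1,2,3,4,4a,5,8,8a-octahydronaphthalene-2-carbaldehyde (trans-fused; C1/C2 mixture) | O=C1C(C)=CC[C@@H]2C(C)(C)CC(C=O)C(O)[C@@]12C | intermediate
7 | 1-O-methanesulfonate of 6 | O=C1C(C)=CC[C@@H]2C(C)(C)CC(C=O)C(OS(C)(=O)=O)[C@@]12C | intermediate
8 | (4aR,8aR)-4,4,7,8a-tetramethyl-8-oxo-3,4,4a,5,8,8a-hexahydronaphthalene-2-carbaldehyde | O=C1C(C)=CC[C@@H]2C(C)(C)CC(C=O)=C[C@@]12C | intermediate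
9 | (4aR,8aR)-2,5,5,8a-tetramethyl-4a,5,6,8a-tetrahydronaphthalen-1(4H)-one | O=C1C(C)=CC[C@@H]2C(C)(C)CC=C[C@@]12C | intermediate
10 | (4aR,8aR)-2,5,5,8a-tetramethyl-4a,5,6,7,8,8a-hexahydronaphthalen-1(4H)-one | O=C1C(C)=CC[C@@H]2C(C)(C)CCC[C@@]12C | intermediate
11 | ent-drima-7,9(11)-diene, (4aR,8aR)-2,5,5,8a-tetramethyl-1-methylidene-1,4,4a,5,6,7,8,8a-octahydronaphthalene | C=C1C(C)=CC[C@@H]2C(C)(C)CCC[C@@]12C | intermediate
12 | 9-{[(1R,4aR,8aS)-2,5,5,8a-tetramethyl-1,4,4a,5,6,7,8,8a-octahydronaphthalen-1-yl]methyl}-9-borabicyclo[3.3.1]nonane | C(B1C2CCCC1CCC2)[C@@H]1C(C)=CC[C@@H]2C(C)(C)CCC[C@@]12C | intermediate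
13 | ent-drimenol, [(1R,4aR,8aR)-2,5,5,8a-tetramethyl-1,4,4a,5,6,7,8,8a-octahydronaphthalen-1-yl]methanol | OC[C@@H]1C(C)=CC[C@@H]2C(C)(C)CCC[C@@]12C | intermediate
14 | 5-({[(1R,4aR,8aR)-2,5,5,8a-tetramethyl-1,4,4a,5,6,7,8,8a-octahydronaphthalen-1-yl]methyl}sulfanyl)-1-phenyl-1H-tetrazole | C(Sc1nnnn1-c1ccccc1)[C@@H]1C(C)=CC[C@@H]2C(C)(C)CCC[C@@]12C | intermediate
15 | 5-({[(1R,4aR,8aR)-2,5,5,8a-tetramethyl-1,4,4a,5,6,7,8,8a-octahydronaphthalen-1-yl]methyl}sulfonyl)-1-phenyl-1H-tetrazole | O=S(=O)(C[C@@H]1C(C)=CC[C@@H]2C(C)(C)CCC[C@@]12C)c1nnnn1-c1ccccc1 | intermediate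
16 | geraniol | CC(C)=CCC/C(C)=C/CO | starting material
17 | geranyl tert-butyldimethylsilyl ether | CC(C)=CCC/C(C)=C/CO[Si](C)(C)C(C)(C)C | intermediate
18 | tert-butyl{[(2E)-5-(3,3-dimethyloxiran-2-yl)-3-methylpent-2-en-1-yl]oxy}dimethylsilane (racemic) | CC1(C)OC1CC/C(C)=C/CO[Si](C)(C)C(C)(C)C | intermediate
19 | (6E)-8-[(tert-butyldimethylsilyl)oxy]-2,6-dimethyloct-6-ene-2,3-diol (racemic) | CC(C)(O)C(O)CC/C(C)=C/CO[Si](C)(C)C(C)(C)C | intermediate
20 | (4E)-6-[(tert-butyldimethylsilyl)oxy]-4-methylhex-4-enal | O=CCC/C(C)=C/CO[Si](C)(C)C(C)(C)C | intermediate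
21 | (S)-4-benzyl-3-propanoyl-1,3-oxazolidin-2-one | CCC(=O)N1[C@@H](Cc2ccccc2)COC1=O | starting material
22 | (4S)-4-benzyl-3-[(2S,3R,6E)-8-[(tert-butyldimethylsilyl)oxy]-3-hydroxy-2,6-dimethyloct-6-enoyl]-1,3-oxazolidin-2-one | O=C1OC[C@H](Cc2ccccc2)N1C(=O)[C@@H](C)[C@H](O)CC/C(C)=C/CO[Si](C)(C)C(C)(C)C | intermediate
23 | methyl (2S,3R,6E)-8-[(tert-butyldimethylsilyl)oxy]-3-hydroxy-2,6-dimethyloct-6-enoate | COC(=O)[C@@H](C)[C@H](O)CC/C(C)=C/CO[Si](C)(C)C(C)(C)C | intermediate
24 | methyl (2S,3R,6E)-8-[(tert-butyldimethylsilyl)oxy]-2,6-dimethyl-3-[(methylsulfonyl)oxy]oct-6-enoate | COC(=O)[C@@H](C)[C@H](OS(C)(=O)=O)CC/C(C)=C/CO[Si](C)(C)C(C)(C)C | intermediate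
25 | methyl (2S,3R,6E)-8-hydroxy-2,6-dimethyl-3-[(methylsulfonyl)oxy]oct-6-enoate | COC(=O)[C@@H](C)[C@H](OS(C)(=O)=O)CC/C(C)=C/CO | intermediate
26 | methyl (2S,3R)-5-[(2S,3S)-3-(hydroxymethyl)-2-methyloxiran-2-yl]-2-methyl-3-[(methylsulfonyl)oxy]pentanoate | COC(=O)[C@@H](C)[C@H](OS(C)(=O)=O)CC[C@]1(C)O[C@H]1CO | intermediate
27 | methyl (2S,3R,6R,7S)-6-hydroperoxy-7,8-dihydroxy-2,6-dimethyl-3-[(methylsulfonyl)oxy]octanoate | COC(=O)[C@@H](C)[C@H](OS(C)(=O)=O)CC[C@@](C)(OO)[C@@H](O)CO | intermediate
28 | methyl (2S)-2-{(3S,6R)-6-[(1S)-1,2-dihydroxyethyl]-6-methyl-1,2-dioxan-3-yl}propanoate | COC(=O)[C@@H](C)[C@@H]1CC[C@](C)([C@@H](O)CO)OO1 | intermediate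
29 | methyl (2S)-2-[(3S,6R)-6-formyl-6-methyl-1,2-dioxan-3-yl]propanoate | COC(=O)[C@@H](C)[C@@H]1CC[C@](C)(C=O)OO1 | intermediate
30 | methyl (2S)-2-[(3S,6R)-6-methyl-6-{2-[(1R,4aR,8aR)-2,5,5,8a-tetramethyl-1,4,4a,5,6,7,8,8a-octahydronaphthalen-1-yl]ethenyl}-1,2-dioxan-3-yl]propanoate (E/Z mixture) | COC(=O)[C@@H](C)[C@@H]1CC[C@](C)(C=C[C@@H]2C(C)=CC[C@@H]3C(C)(C)CCC[C@@]23C)OO1 | intermediate
31 | methyl (2S)-2-[(3S,6S)-6-methyl-6-{2-[(1R,4aR,8aR)-2,5,5,8a-tetramethyl-1,4,4a,5,6,7,8,8a-octahydronaphthalen-1-yl]ethyl}-1,2-dioxan-3-yl]propanoate | COC(=O)[C@@H](C)[C@@H]1CC[C@](C)(CC[C@@H]2C(C)=CC[C@@H]3C(C)(C)CCC[C@@]23C)OO1 | target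

**Count and risks**

Total step count: 24. Longest linear sequence: 13 steps (steps 1–11, 23, 24 from carvone; equally steps 12–22, 23, 24 from geraniol).

Steps most likely to fail:

Step 4. The iron enolate may be protonated by the alcohol solvent before it closes on the hindered neopentyl aldehyde, or the β-hydroxy ketone aldolate may reopen by retro-aldol cleavage, so that the two bonds are not formed in one operation. Fallback: starting from 4, the two bond formations are separated. Iron-hydride reductive olefin coupling with acrolein under fully protic conditions (Fe(acac)3, PhSiH3, EtOH/(CH2OH)2, 60 °C) is run to the open (1S,6R)-1,3-dimethyl-6-(2-methyl-5-oxopentan-2-yl)-2-oxocyclohex-3-ene-1-carbaldehyde F1. Piperidinium acetate in toluene then closes ring A by intramolecular aldol condensation; only the CH2CHO terminus can enolise and the C10 aldehyde is the only acceptor that gives a fused six-membered ring. This delivers the enal directly and returns to the route at 8.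

Step 21. Base may trigger Grob-type C12–C13 fragmentation of the β-hydroxy hydroperoxide, or β-elimination of the mesylate through the ester enolate followed by unselective oxa-Michael reclosure, in competition with the 6-exo-tet displacement. Fallback: starting from 27, TBSOTf/2,6-lutidine silylates both hydroxyls and the hydroperoxide to give the tris-silylated mesylate F2. One equivalent of Bu4NF in THF at −40 °C cleaves only the much more labile silyl peroxide, and the free peroxy anion cyclises with no alkoxide or alkoxide base present, giving the bis-silyl ether dioxane F3. HF·pyridine then releases the diol, returning to the route at 28.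

Step 23. The hindered α-sulfonyl carbanion may add slowly to the α-quaternary aldehyde and act instead as a base toward the ester (enolisation and ring-opening β-elimination of the peroxide), or the congested adduct may fail in the Smiles rearrangement. Fallback: starting from 13, I2/PPh3/imidazole gives ent-drimenyl iodide F4, and heating with PPh3 (neat, 110 °C) gives the ent-drimenyl triphenylphosphonium iodide F5. The salt-free, less basic ylide (NaN(SiMe3)2, THF, −78 °C) is then combined with 29 in a Wittig olefination, returning to the route at 30.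

Further compounds
F1 | step 4 | (1S,6R)-1,3-dimethyl-6-(2-methyl-5-oxopentan-2-yl)-2-oxocyclohex-3-ene-1-carbaldehyde | O=C1C(C)=CC[C@H](C(C)(C)CCC=O)[C@@]1(C)C=O
F2 | step 21 | methyl (2S,3R,6R,7S)-7,8-bis[(tert-butyldimethylsilyl)oxy]-6-[(tert-butyldimethylsilyl)peroxy]-2,6-dimethyl-3-[(methylsulfonyl)oxy]octanoate | COC(=O)[C@@H](C)[C@H](OS(C)(=O)=O)CC[C@@](C)(OO[Si](C)(C)C(C)(C)C)[C@@H](O[Si](C)(C)C(C)(C)C)CO[Si](C)(C)C(C)(C)C
F3 | step 21 | methyl (2S)-2-{(3S,6R)-6-[(1S)-1,2-bis[(tert-butyldimethylsilyl)oxy]ethyl]-6-methyl-1,2-dioxan-3-yl}propanoate | COC(=O)[C@@H](C)[C@@H]1CC[C@](C)([C@@H](O[Si](C)(C)C(C)(C)C)CO[Si](C)(C)C(C)(C)C)OO1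
F4 | step 23 | (1R,4aR,8aR)-1-(iodomethyl)-2,5,5,8a-tetramethyl-1,4,4a,5,6,7,8,8a-octahydronaphthalene | IC[C@@H]1C(C)=CC[C@@H]2C(C)(C)CCC[C@@]12C
F5 | step 23 | {[(1R,4aR,8aR)-2,5,5,8a-tetramethyl-1,4,4a,5,6,7,8,8a-octahydronaphthalen-1-yl]methyl}triphenylphosphonium iodide | [I-].C([P+](c1ccccc1)(c1ccccc1)c1ccccc1)[C@@H]1C(C)=CC[C@@H]2C(C)(C)CCC[C@@]12C
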